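If you take over these flasks, here is what I reckoned before any of them had finished.

the same everywhere: time 12 h
- east: substrate 0.10 M; partner 0.0600 M (fed, over 10 h); all else is in the flask from the start; the feed brings no volume worth counting
- north-east: substrate 0.10 M (fed, over 10 h); partner 0.0600 M; all else is in the flask from the start; the feed brings no volume worth counting
- north-west: substrate 0.10 M; partner 0.0600 M; everything together at the start

    partner → decomposed reagent (k1 = 0.020 /min)
    target ⇌ isomer of the product (K2 = 3.0, k2 = 0.0031 /min)
    substrate + partner → target, rate k3*[substrate]^2*[partner] (k3 = 16 /M²/min)

1. the flask that comes out highest in amount of isomer of the product, in percent of the substrate charged, or "all alike" when all lie within 1.5 percentage points (east / north-east / north-west / all alike)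
2. isomer of the product at the end, in percent of the substrate charged, east
3. isomer of the product at the end, in percent of the substrate charged, north-east
4. isomer of the product at the end, in percent of the substrate charged, north-west

I counted what was left, not what was made. Coupling and decomposition both carry [partner], so it cancels from their ratio, the selectivity factor: the square of [substrate] over the square of 0.0354 M, the even-share level, at which partner couples as often as it decomposes. Summed over a run, partner spent equals substrate lost plus the square of that level times the rise in reciprocal [substrate]. The pace of partner drops out, so I expected 0.0517 M of substrate left in both east and north-west, still above the even-share level.

Target and isomer of the product relax with a half-life of 2.79 h towards 75.0% isomer, so I followed the gap left. Taking north-west's coupling as coming at the start leaves 5.10% of the gap and gives 34.4% isomer. Taking east's coupling as even over the feed leaves 22.5% and gives 28.1%. I asked that east not be stopped early, since its youngest target gets 2.00 h after the feed, less than that half-life. In north-east, I put fed [substrate] at 0.00833 M after one partner lifetime, less than the even-share level, and from the share of partner that couples at that level I expected about 2.25% isomer.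

The forecast gave 28.4%, 2.6% and 34.2% for east, north-east and north-west, and put north-west first, since “the late-formed product in the partner-fed flask has less time”.

The flasks gave 28.1%, 2.44% and 34.3%, with north-west highest. I then took the neighbour of north-west charged with 0.15 M of partner. The same balance gave 0.0159 M of substrate left, or 15.9% of the charge, and that amount is below the even-share level. With the same 5.10% of the gap, that meant 59.8% isomer. That flask ended with 15.9% of substrate and 59.7% of isomer of the product.

(The numbers of this flask come from no measurement; the result is computed.)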